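The numbers in the tables were generated by integration from invented constants, and the scatter is random.

A small charge of substrate can leave the flask by two routes: with coupling partner it gives side product, or on its own it gives intermediate A, from which intermediate B and then, with more partner, target can follow.

| flask | substrate | coupling partner | remark | time |
|---|---|---|---|---|
| spring | 1 M (fed, over 80 s) | 0.75 equiv | run made earlier; the fed solution adds 0.25 times the starting volume |  |
| midnight | 1 M (fed, over 80 s) | 1.3 equiv | run made earlier; the fed solution adds 0.25 times the starting volume |  |
| eta | 1.0 M (fed, over 80 s) | 0.950 equiv | the fed solution adds 0.25 times the starting volume | 30 min |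
| delta | 1.0 M (fed, over 80 s) | 1.40 equiv | the fed solution adds 0.25 times the starting volume | 30 min |
| zeta | 1.0 M (fed, over 80 s) | 2.10 equiv | the fed solution adds 0.25 times the starting volume | 30 min |

| run | time / min | substrate / % | target / % | side product / % | intermediate B / % |
|---|---|---|---|---|---|
| spring | 6.00 | 78.8 | 2.3 | 14.6 | 1.3 |
| spring | 12.0 | 63.6 | 5.9 | 25.4 | 2.4 |
| spring | 20.0 | 49.1 | 11.2 | 33.2 | 2.9 |
| spring | 25.0 | 43.4 | 13.0 | 36.3 | 3.4 |
| spring | 30.0 | 38.3 | 15.1 | 38.0 | 2.1 |
| midnight | 2.50 | 87.1 | 0.9 | 10.5 | 0 |
| midnight | 8.00 | 61.7 | 4.0 | 31.4 | 1.1 |
| midnight | 15.0 | 43.0 | 7.1 | 45.4 | 1.4 |
| midnight | 20.0 | 33.7 | 10.4 | 52.6 | 1.1 |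
| midnight | 30.0 | 21.4 | 13.3 | 60.6 | 0.2 |

(readings scatter by 0.5 percentage points)

- which of these there is most of at the end, counted by the substrate in it, eta (substrate / target / intermediate B / side product)
- which of these there is most of at the end, counted by the substrate in it, delta (substrate / target / intermediate B / side product)
- which of these there is most of at the end, counted by the substrate in it, zeta (substrate / target / intermediate B / side product)
- how much there is at the end of the one of these that leads, in percent of the substrate charged: eta
- how much there is at the end of the one of these that leads, in percent of the substrate charged: delta
- how much there is at the end of the one of these that leads, in percent of the substrate charged: zeta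

- amounts are per litre of the starting volume; all of the dose is in the solution fed
- candidate steps: substrate + coupling partner -> side product; substrate -> intermediate A; intermediate A -> intermediate B; coupling partner + intermediate B -> target; intermediate A -> decomposed reagent

The earlier runs seem to contradict each other. Target consumes partner, yet at 30.0 min the spring run, with 0.75 equiv, holds 15.1% of target, more than the 13.3% of the midnight run, with 1.3 equiv.

The two routes clear this up. Both rates carry c(substrate), so it cancels from their ratio, and this split (a selectivity factor) is c(coupling partner) over a constant level. The substrate gone by the lone route is whatever is neither substrate nor side product: 23.7% in spring, but 18.0% in midnight, less. Midnight, with the larger charge of partner, has sent less substrate down the route to target than spring.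

The level comes from solving each run at both ends and joining them. Counted as the charge over the volume after the feed, c(coupling partner) in spring starts at 0.600 M, and at 30.0 min, less what side product and target took, it is 0.175 M. In midnight it goes from 1.04 M to 0.449 M. Taking the mean of the two ends, times lone-route loss, over side product gives 0.242 M for spring and 0.221 M for midnight. Their mean is the crossover level c_cross, the partner concentration at which both routes take substrate equally, here an estimate from scattered readings: 0.231 M.

At the start the split is then 3.28 in eta, 4.84 in delta and 7.26 in zeta. At the start of each of these flasks, c_cross stands lower than c(coupling partner), so this reckoning puts the side-product route ahead of the lone route then; it gives shares, not amounts.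

The forecast says “side product leads in all three runs”, at 47.5% (44.5% to 50.5%) in eta, 63.5% (60.5% to 66.5%) in delta and 77% (73% to 81%) in zeta.

Side product does lead, at 47.5% in eta, 63.3% in delta and 78.4% in zeta.

    substrate + coupling partner → side product (k = 0.0599 /M/min)
    substrate → intermediate A (k = 0.0129 /min)
    intermediate A → intermediate B (k = 0.826 /min)
    coupling partner + intermediate B → target (k = 0.837 /M/min)
    intermediate A → decomposed reagent (k = 0.245 /min)

Target falls from 14.4% in eta to 9.73% in zeta. With 35% of its partner left at the end, the mean of eta's two ends over c_cross gives a split of 2.21, and side product over lone-route loss in eta stands at 2.27. A neighbouring flask like eta, with 0.380 equiv of partner and 14.9% of it left, gives a split of 0.754 the same way, and its side product over lone-route loss stands at 0.736.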